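The route rests on closing the seven-membered ring B between C9 and C10 by an intramolecular Nozaki–Hiyama–Kishi reaction. The feature exploited is the allylic alcohol C10(O)–C9=C8(CH3) of ring B, whose carbinol carbon C10 hangs on the quaternary ring-fusion carbon C1: a (Z)-alkenyl iodide at C9 adds to a non-enolisable C10 aldehyde. In one operation this forms the C9–C10 bond, the cycloheptene with its trisubstituted alkene in place and the C10 stereocentre. The precursor is a fully substituted cyclopentane (ring A) carrying C1 (methyl, formyl), the C4 tertiary carbinol and, at C5, the C6 aryl ester side chain that ends in the (Z)-iodoalkene.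

Key step: step 14

Remark: daucane numbering is used: C1 is the quaternary ring-fusion carbon (CH3), C4 the carbinol carbon bearing isopropyl, C5 the ring-fusion CH, C6 the aryl ester carbon, C8 the methyl-bearing alkene carbon and C10 the tiglate carbon. The α face is the face of H-5, O-4 and C10. Compounds 1, 2, 16, 21 and 29 are taken as commercial. Aldehyde 26 is drawn open although it may rest as the lactol with the cis C4 hydroxyl.

Step 1
Reactants: 1 3-methylcyclopent-2-en-1-one; 2 (2-methylprop-1-en-1-yl)magnesium bromide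
Product: 4 trimethyl{[(3R)-3-methyl-3-(2-methylprop-1-en-1-yl)cyclopent-1-en-1-yl]oxy}silane, via aluminium enolate 3 (not isolated)
Conditions: 2, Me2AlCl, Et2O, 0 °C; then 1, copper thiophene-2-carboxylate Cu(O2CC4H3S) (5 mol%), chiral phosphinamine ligand (SimplePhos type, 6 mol%), Et2O, −30 °C; then TMSOTf, −30 to 0 °C
Reagents that add atoms: (2-methylprop-1-en-1-yl)magnesium bromide 2, CC(C)=C[Mg]Br (transferred as the alane CC(C)=C[Al](C)C); trimethylsilyl triflate, C[Si](C)(C)OS(=O)(=O)C(F)(F)F
Why: Copper-catalysed asymmetric conjugate addition of an alkenylaluminium reagent to a β-substituted cyclic enone should set the C1 quaternary centre under ligand control (ligand antipode chosen for 3R), and silylation of the aluminium enolate fixes the enolate toward C5.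

Step 2
Reactants: 4 trimethyl{[(3R)-3-methyl-3-(2-methylprop-1-en-1-yl)cyclopent-1-en-1-yl]oxy}silane
Product: 7 (3R)-3-methyl-2-methylidene-3-(2-methylprop-1-en-1-yl)cyclopentan-1-one, via Mannich base 5 (not isolated), via methiodide 6 (not isolated)
Conditions: Me2N=CH2+ I− (Eschenmoser's salt), CH2Cl2, rt; then MeI; then DBU, rt
Reagents that add atoms: Eschenmoser's salt, C=[N+](C)C.[I-]
Why: Mannich reaction of the regiodefined silyl enol ether occurs only at C5, and quaternisation with E1cB elimination should give the exo-methylene ketone, which cannot move into the ring because C1 is quaternary.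

Step 3
Reactants: 7 (3R)-3-methyl-2-methylidene-3-(2-methylprop-1-en-1-yl)cyclopentan-1-one
Product: 8 (3R)-3-methyl-2-methylidene-3-(2-methylprop-1-en-1-yl)-1-(propan-2-yl)cyclopentan-1-ol (both C4 epimers)
Conditions: iPrMgCl, CeCl3, THF, −78 °C
Reagents that add atoms: isopropylmagnesium chloride, CC(C)[Mg]Cl
Why: Organocerium 1,2-addition to the enone carbonyl gives the tertiary allylic alcohol; the C4 configuration is not controlled here and need not be, because step 4 erases it.

Step 4
Reactants: 8 (3R)-3-methyl-2-methylidene-3-(2-methylprop-1-en-1-yl)-1-(propan-2-yl)cyclopentan-1-ol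
Product: 9 [(5R)-5-methyl-5-(2-methylprop-1-en-1-yl)-2-(propan-2-yl)cyclopent-1-en-1-yl]methanol
Conditions: Ph3SiOReO3 (2 mol%), Et2O, −50 to 0 °C
Reagents that add atoms: none
Why: Perrhenate-catalysed 1,3-transposition of the allylic alcohol ([3,3] shift of the perrhenate ester) should converge both epimers of 8 to the primary allylic alcohol with the more stable tetrasubstituted ring alkene.

Step 5
Reactants: 9 [(5R)-5-methyl-5-(2-methylprop-1-en-1-yl)-2-(propan-2-yl)cyclopent-1-en-1-yl]methanol
Product: 10 [(1R,2R,5S)-2-methyl-2-(2-methylprop-1-en-1-yl)-5-(propan-2-yl)-6-oxabicyclo[3.1.0]hexan-1-yl]methanol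
Conditions: Ti(OiPr)4, D-(−)-diethyl tartrate, t-BuOOH, 4 Å MS, CH2Cl2, −20 °C
Reagents that add atoms: tert-butyl hydroperoxide, CC(C)(C)OO
Why: Sharpless asymmetric epoxidation; D-(−)-tartrate should deliver the oxygen to the α face (the face of the C1 alkenyl group), so the C4–O bond is set by the reagent and the isolated alkene is untouched.

Step 6
Reactants: 10 [(1R,2R,5S)-2-methyl-2-(2-methylprop-1-en-1-yl)-5-(propan-2-yl)-6-oxabicyclo[3.1.0]hexan-1-yl]methanol
Product: 12 (1S,3R)-3-methyl-2-methylidene-3-(2-methylprop-1-en-1-yl)-1-(propan-2-yl)cyclopentan-1-ol, via iodo epoxide 11 (not isolated)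
Conditions: I2, PPh3, imidazole, THF, 0 °C; then Zn, AcOH, EtOH, rt
Reagents that add atoms: none
Why: Appel iodination and zinc-mediated reductive β-elimination of the iodo epoxide should restore the exocyclic alkene and free the C4 tertiary alcohol as a single epimer, because the C4–O bond is never broken.

Step 7
Reactants: 12 (1S,3R)-3-methyl-2-methylidene-3-(2-methylprop-1-en-1-yl)-1-(propan-2-yl)cyclopentan-1-ol
Product: 14 (1S,2S,3R)-2-(hydroxymethyl)-3-methyl-3-(2-methylprop-1-en-1-yl)-1-(propan-2-yl)cyclopentan-1-ol, via alkylborane 13 (not isolated)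
Conditions: 9-BBN, THF, 0 °C to rt; then NaOH, H2O2, 0 °C
Reagents that add atoms: hydrogen peroxide, OO
Why: Uncatalysed hydroboration of the 1,1-disubstituted allylic alcohol (Still–Barrish anti selectivity) should put hydrogen on C5 from the α face, anti to the C4 isopropyl and C1 methyl groups, so that C6 ends trans to the C4 hydroxyl; the hindered trisubstituted alkenyl group reacts much more slowly with 9-BBN.

Step 8
Reactants: 14 (1S,2S,3R)-2-(hydroxymethyl)-3-methyl-3-(2-methylprop-1-en-1-yl)-1-(propan-2-yl)cyclopentan-1-ol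
Product: 15 (1R,2S,5R)-2-hydroxy-5-methyl-5-(2-methylprop-1-en-1-yl)-2-(propan-2-yl)cyclopentane-1-carbaldehyde
Conditions: TEMPO (cat.), PhI(OAc)2, CH2Cl2, rt
Reagents that add atoms: none
Why: Oxoammonium oxidation is selective for the primary alcohol and mild enough to avoid C5 epimerisation or retro-aldol cleavage of the β-hydroxy aldehyde.

Step 9
Reactants: 15 (1R,2S,5R)-2-hydroxy-5-methyl-5-(2-methylprop-1-en-1-yl)-2-(propan-2-yl)cyclopentane-1-carbaldehyde; 16 3-bromoprop-1-yne
Product: 17 (1S,2S,3R)-2-[(1S)-1-hydroxybut-3-yn-1-yl]-3-methyl-3-(2-methylprop-1-en-1-yl)-1-(propan-2-yl)cyclopentan-1-ol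
Conditions: In powder, THF/H2O, rt
Reagents that add atoms: 3-bromoprop-1-yne 16, C#CCBr
Why: Barbier propargylation through the allenylindium (SE2′) gives the homopropargylic alcohol; in the chelate between the C4 hydroxyl and the aldehyde the axial C4 isopropyl blocks one face, so the nucleophile should enter anti to it and give the (S)-carbinol at C6.

Step 10
Reactants: 17 (1S,2S,3R)-2-[(1S)-1-hydroxybut-3-yn-1-yl]-3-methyl-3-(2-methylprop-1-en-1-yl)-1-(propan-2-yl)cyclopentan-1-ol
Product: 20 (1S,2S,3R)-2-[(1S,3Z)-1-hydroxy-4-iodo-3-methylbut-3-en-1-yl]-3-methyl-3-(2-methylprop-1-en-1-yl)-1-(propan-2-yl)cyclopentan-1-ol, via (E)-alkenylalane 18 (not isolated), via (Z)-alkenylalane 19 (not isolated)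
Conditions: Me3Al, Cp2ZrCl2, (CH2Cl)2, rt then reflux; then I2, THF, −30 °C
Reagents that add atoms: trimethylaluminium, C[Al](C)C; iodine, II
Why: Zirconium-catalysed syn-methylalumination, chelation-driven isomerisation of the alkenylalane toward the C6 alkoxide and iodinolysis with retention (Negishi anti-carbometallation of homopropargylic alcohols) should give the (Z)-iodoalkene with the methyl group on C8.

Step 11
Reactants: 21 4-hydroxybenzoic acid
Product: 23 4-[(tert-butyldimethylsilyl)oxy]benzoic acid, via bis-silylated acid 22 (not isolated)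
Conditions: TBSCl, imidazole, DMF, rt; then K2CO3, MeOH/THF/H2O, rt
Reagents that add atoms: tert-butyldimethylsilyl chloride, CC(C)(C)[Si](C)(C)Cl
Why: Double silylation followed by selective solvolysis of the labile silyl ester leaves the phenol protected as its silyl ether.

Step 12
Reactants: 20 the (Z)-iodoalkenyl diol; 23 4-[(tert-butyldimethylsilyl)oxy]benzoic acid
Product: 24 (1S,3Z)-1-[(1S,2S,5R)-2-hydroxy-5-methyl-5-(2-methylprop-1-en-1-yl)-2-(propan-2-yl)cyclopentyl]-4-iodo-3-methylbut-3-en-1-yl 4-[(tert-butyldimethylsilyl)oxy]benzoate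
Conditions: EDC·HCl, DMAP, CH2Cl2, rt to 40 °C
Reagents that add atoms: 4-[(tert-butyldimethylsilyl)oxy]benzoic acid 23, OC(=O)c1ccc(O[Si](C)(C)C(C)(C)C)cc1
Why: Steglich esterification acylates the secondary C6 hydroxyl with retention; the tertiary C4 hydroxyl is too hindered to react.

Step 13
Reactants: 24 the aryl ester
Product: 26 (1S,3Z)-1-[(1S,2S,5S)-5-formyl-2-hydroxy-5-methyl-2-(propan-2-yl)cyclopentyl]-4-iodo-3-methylbut-3-en-1-yl 4-[(tert-butyldimethylsilyl)oxy]benzoate, via vicinal diol 25 (not isolated)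
Conditions: OsO4 (2 mol%), NaIO4, 2,6-lutidine, dioxane/H2O, rt
Reagents that add atoms: OsO4, O=[Os](=O)(=O)=O (oxygen of the aldehyde; reoxidised by NaIO4, [Na+].[O-]I(=O)(=O)=O)
Why: Lemieux–Johnson cleavage; OsO4 should dihydroxylate the electron-rich trisubstituted alkene in preference to the electron-poor iodoalkene, and periodate cleavage unveils the C10 aldehyde.

Step 14
Reactants: 26 the iodoalkenyl aldehyde
Product: 28 (3S,3aS,4S,8R,8aS)-3,8-dihydroxy-6,8a-dimethyl-3-(propan-2-yl)-1,2,3,3a,4,5,8,8a-octahydroazulen-4-yl 4-[(tert-butyldimethylsilyl)oxy]benzoate, via alkenylchromium species 27 (not isolated)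
Conditions: CrCl2 (excess), NiCl2 (cat.), DMSO, rt, high dilution
Reagents that add atoms: none
Why: Zerovalent nickel (formed from NiCl2 by CrCl2) inserts into the C9–I bond with retention of the (Z)-geometry, transmetallation gives the alkenyl trivalent chromium species 27, and this adds to the C10 aldehyde, the seven-membered ring closing in a 7-exo-trig mode at the carbonyl with the C8=C9 alkene ending endocyclic. The closest known reaction type is the intramolecular Nozaki–Hiyama–Kishi cyclisation of iodoalkenyl aldehydes to medium-ring allylic alcohols. The (Z)-iodide fixed in step 10 is required so that C7 and C10 are cis on the new ring alkene. At the new stereocentre C10 the chromium-bound oxygen should settle on the α face, anti to the angular C1 methyl and within reach of the cis C4 hydroxyl that can coordinate chromium, which gives the 10α (R) alcohol. The aldehyde is neopentyl and non-enolisable, so neither epimerisation nor aldol side reactions can occur, and the aryl ester and silyl ether are inert to the organochromium reagent. High dilution is needed to favour ring closure over intermolecular coupling.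

Step 15
Reactants: 28 the cycloheptenol; 29 tiglic acid [(2E)-2-methylbut-2-enoic acid]
Product: 31 (3S,3aS,4S,8R,8aS)-4-({4-[(tert-butyldimethylsilyl)oxy]benzoyl}oxy)-3-hydroxy-6,8a-dimethyl-3-(propan-2-yl)-1,2,3,3a,4,5,8,8a-octahydroazulen-8-yl (2E)-2-methylbut-2-enoate, via mixed anhydride 30 (not isolated)
Conditions: 29, 2,4,6-trichlorobenzoyl chloride, Et3N, toluene, rt; then 28, DMAP, 60 °C
Reagents that add atoms: tiglic acid 29, C/C=C(\C)C(O)=O
Why: Yamaguchi esterification acylates the hindered secondary allylic C10 hydroxyl with retention while the tertiary C4 hydroxyl stays free, and the (E)-tiglate is the stable alkene isomer.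

Step 16
Reactants: 31 the silyl-protected diester
Product: 32 (3S,3aS,4S,8R,8aS)-3-hydroxy-4-[(4-hydroxybenzoyl)oxy]-6,8a-dimethyl-3-(propan-2-yl)-1,2,3,3a,4,5,8,8a-octahydroazulen-8-yl (2E)-2-methylbut-2-enoate (target)
Conditions: HF·pyridine, pyridine/THF, 0 °C to rt
Reagents that add atoms: none
Why: Fluoride-mediated desilylation frees the phenol; both esters and the tertiary alcohol are stable to buffered HF.

Compound list
1 | 3-methylcyclopent-2-en-1-one | CC1=CC(=O)CC1 | starting material
2 | (2-methylprop-1-en-1-yl)magnesium bromide | CC(C)=C[Mg]Br | starting material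
3 | dimethylaluminium enolate (toward C5) of 3-methyl-3-(2-methylprop-1-en-1-yl)cyclopentanone | C[Al](C)OC1=C[C@](C=C(C)C)(C)CC1 | intermediate
4 | trimethyl{[(3R)-3-methyl-3-(2-methylprop-1-en-1-yl)cyclopent-1-en-1-yl]oxy}silane | C[Si](C)(C)OC1=C[C@](C=C(C)C)(C)CC1 | intermediate
5 | (3R)-2-[(dimethylamino)methyl]-3-methyl-3-(2-methylprop-1-en-1-yl)cyclopentan-1-one (C2 epimers) | CN(C)CC1[C@](C=C(C)C)(C)CCC1=O | intermediate
6 | {[(2R)-2-methyl-2-(2-methylprop-1-en-1-yl)-5-oxocyclopentyl]methyl}trimethylammonium iodide | C[N+](C)(C)CC1[C@](C=C(C)C)(C)CCC1=O.[I-] | intermediate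
7 | (3R)-3-methyl-2-methylidene-3-(2-methylprop-1-en-1-yl)cyclopentan-1-one | C=C1[C@](C=C(C)C)(C)CCC1=O | intermediate
8 | (3R)-3-methyl-2-methylidene-3-(2-methylprop-1-en-1-yl)-1-(propan-2-yl)cyclopentan-1-ol, both carbinol epimers | C=C1[C@](C=C(C)C)(C)CCC1(O)C(C)C | intermediate
9 | [(5R)-5-methyl-5-(2-methylprop-1-en-1-yl)-2-(propan-2-yl)cyclopent-1-en-1-yl]methanol | OCC1=C(C(C)C)CC[C@]1(C)C=C(C)C | intermediate
10 | [(1R,2R,5S)-2-methyl-2-(2-methylprop-1-en-1-yl)-5-(propan-2-yl)-6-oxabicyclo[3.1.0]hexan-1-yl]methanol | OC[C@@]12O[C@]1(C(C)C)CC[C@]2(C)C=C(C)C | intermediate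
11 | (1S,2R,5S)-1-(iodomethyl)-2-methyl-2-(2-methylprop-1-en-1-yl)-5-(propan-2-yl)-6-oxabicyclo[3.1.0]hexane | IC[C@@]12O[C@]1(C(C)C)CC[C@]2(C)C=C(C)C | intermediate
12 | (1S,3R)-3-methyl-2-methylidene-3-(2-methylprop-1-en-1-yl)-1-(propan-2-yl)cyclopentan-1-ol | C=C1[C@](C=C(C)C)(C)CC[C@]1(O)C(C)C | intermediate
13 | B-alkyl-9-borabicyclo[3.3.1]nonane adduct of 12 (boron on C6, ring configuration as in 14) | C1CCC2CCCC1B2C[C@@H]1[C@](C=C(C)C)(C)CC[C@]1(O)C(C)C | intermediate
14 | (1S,2S,3R)-2-(hydroxymethyl)-3-methyl-3-(2-methylprop-1-en-1-yl)-1-(propan-2-yl)cyclopentan-1-ol | OC[C@@H]1[C@](C=C(C)C)(C)CC[C@]1(O)C(C)C | intermediate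
15 | (1R,2S,5R)-2-hydroxy-5-methyl-5-(2-methylprop-1-en-1-yl)-2-(propan-2-yl)cyclopentane-1-carbaldehyde | O=C[C@@H]1[C@](C=C(C)C)(C)CC[C@]1(O)C(C)C | intermediate
16 | 3-bromoprop-1-yne (propargyl bromide) | C#CCBr | starting material
17 | (1S,2S,3R)-2-[(1S)-1-hydroxybut-3-yn-1-yl]-3-methyl-3-(2-methylprop-1-en-1-yl)-1-(propan-2-yl)cyclopentan-1-ol | C#CC[C@H](O)[C@@H]1[C@](C=C(C)C)(C)CC[C@]1(O)C(C)C | intermediate
18 | (E)-alkenyl(dimethyl)aluminium from syn-methylalumination of 17 (drawn with free hydroxyls) | C[Al](C)/C=C(C)/C[C@H](O)[C@@H]1[C@](C=C(C)C)(C)CC[C@]1(O)C(C)C | intermediate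
19 | (Z)-alkenyl(dimethyl)aluminium, the chelated isomer of 18 (drawn with free hydroxyls) | C[Al](C)/C=C(C)\C[C@H](O)[C@@H]1[C@](C=C(C)C)(C)CC[C@]1(O)C(C)C | intermediate
20 | (1S,2S,3R)-2-[(1S,3Z)-1-hydroxy-4-iodo-3-methylbut-3-en-1-yl]-3-methyl-3-(2-methylprop-1-en-1-yl)-1-(propan-2-yl)cyclopentan-1-ol | I/C=C(C)\C[C@H](O)[C@@H]1[C@](C=C(C)C)(C)CC[C@]1(O)C(C)C | intermediate
21 | 4-hydroxybenzoic acid | OC(=O)c1ccc(O)cc1 | starting material
22 | tert-butyldimethylsilyl 4-[(tert-butyldimethylsilyl)oxy]benzoate | CC(C)(C)[Si](C)(C)OC(=O)c1ccc(O[Si](C)(C)C(C)(C)C)cc1 | intermediate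
23 | 4-[(tert-butyldimethylsilyl)oxy]benzoic acid | OC(=O)c1ccc(O[Si](C)(C)C(C)(C)C)cc1 | intermediate
24 | (1S,3Z)-1-[(1S,2S,5R)-2-hydroxy-5-methyl-5-(2-methylprop-1-en-1-yl)-2-(propan-2-yl)cyclopentyl]-4-iodo-3-methylbut-3-en-1-yl 4-[(tert-butyldimethylsilyl)oxy]benzoate | I/C=C(C)\C[C@H](OC(=O)c1ccc(O[Si](C)(C)C(C)(C)C)cc1)[C@@H]1[C@](C=C(C)C)(C)CC[C@]1(O)C(C)C | intermediate
25 | vicinal diol from dihydroxylation of the 2-methylprop-1-enyl group of 24 (new carbinol centre unassigned) | I/C=C(C)\C[C@H](OC(=O)c1ccc(O[Si](C)(C)C(C)(C)C)cc1)[C@@H]1[C@](C(O)C(C)(C)O)(C)CC[C@]1(O)C(C)C | intermediate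
26 | (1S,3Z)-1-[(1S,2S,5S)-5-formyl-2-hydroxy-5-methyl-2-(propan-2-yl)cyclopentyl]-4-iodo-3-methylbut-3-en-1-yl 4-[(tert-butyldimethylsilyl)oxy]benzoate | I/C=C(C)\C[C@H](OC(=O)c1ccc(O[Si](C)(C)C(C)(C)C)cc1)[C@@H]1[C@](C=O)(C)CC[C@]1(O)C(C)C | intermediate
27 | (Z)-alkenylchromium dichloride formed from 26 at C9 | Cl[Cr](Cl)/C=C(C)\C[C@H](OC(=O)c1ccc(O[Si](C)(C)C(C)(C)C)cc1)[C@@H]1[C@](C=O)(C)CC[C@]1(O)C(C)C | intermediate
28 | (3S,3aS,4S,8R,8aS)-3,8-dihydroxy-6,8a-dimethyl-3-(propan-2-yl)-1,2,3,3a,4,5,8,8a-octahydroazulen-4-yl 4-[(tert-butyldimethylsilyl)oxy]benzoate | O[C@@H]1C=C(C)C[C@H](OC(=O)c2ccc(O[Si](C)(C)C(C)(C)C)cc2)[C@@H]2[C@]1(C)CC[C@]2(O)C(C)C | intermediate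
29 | tiglic acid, (2E)-2-methylbut-2-enoic acid | C/C=C(\C)C(O)=O | starting material
30 | (2E)-2-methylbut-2-enoic 2,4,6-trichlorobenzoic anhydride | C/C=C(\C)C(=O)OC(=O)c1c(Cl)cc(Cl)cc1Cl | intermediate
31 | (3S,3aS,4S,8R,8aS)-4-({4-[(tert-butyldimethylsilyl)oxy]benzoyl}oxy)-3-hydroxy-6,8a-dimethyl-3-(propan-2-yl)-1,2,3,3a,4,5,8,8a-octahydroazulen-8-yl (2E)-2-methylbut-2-enoate | C/C=C(\C)C(=O)O[C@@H]1C=C(C)C[C@H](OC(=O)c2ccc(O[Si](C)(C)C(C)(C)C)cc2)[C@@H]2[C@]1(C)CC[C@]2(O)C(C)C | intermediate
32 | (3S,3aS,4S,8R,8aS)-3-hydroxy-4-[(4-hydroxybenzoyl)oxy]-6,8a-dimethyl-3-(propan-2-yl)-1,2,3,3a,4,5,8,8a-octahydroazulen-8-yl (2E)-2-methylbut-2-enoate | C/C=C(\C)C(=O)O[C@@H]1C=C(C)C[C@H](OC(=O)c2ccc(O)cc2)[C@@H]2[C@]1(C)CC[C@]2(O)C(C)C | target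

Total step count: 16. Longest linear sequence: 15 steps (steps 1 to 10 and 12 to 16; step 11 is a side branch).

Steps most likely to fail

Step 14 (key step). The addition may discriminate poorly between the two faces of the C10 aldehyde, or place the chromium alkoxide on the β face, so that the 10-epimer is formed. The fallback sets out from 26: the same cyclisation then gives the 10-epimeric alcohol F1. F1 is esterified with tiglic acid 29 under Mitsunobu conditions (PPh3, DIAD, toluene), which inverts C10 in the esterification itself. The fallback comes back to the route at 31.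

Step 7. The hydroboration may lose facial selectivity (for example if an O-borinate on the α face reverses the steric bias), or the borane may attack the alkenyl group on C1. The fallback sets out from 10 and avoids the exocyclic alkene altogether. Oxidation with Dess–Martin periodinane gives the epoxy aldehyde F2. SmI2 in THF/MeOH at −90 °C then cleaves the C5–O bond next to the carbonyl, and kinetic protonation of the samarium enolate from the less hindered α face, next to the C4 alkoxide, should give 15. The fallback comes back at 15 and bypasses steps 6 to 8.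

Step 9. Chelation between the C4 hydroxyl and the aldehyde may be weak in the aqueous medium, so that the propargylation gives a mixture at C6. The fallback sets out from 15 and replaces substrate control by catalyst control: allenylboronic acid pinacol ester is added under a chiral BINOL-derived phosphoric acid catalyst, which sets C6 through the catalyst. It comes back at 17 and makes no new compound (F0).

Further compounds
F1 | step 14 | (3S,3aS,4S,8S,8aS)-3,8-dihydroxy-6,8a-dimethyl-3-(propan-2-yl)-1,2,3,3a,4,5,8,8a-octahydroazulen-4-yl 4-[(tert-butyldimethylsilyl)oxy]benzoate (10-epimer of 28) | O[C@H]1C=C(C)C[C@H](OC(=O)c2ccc(O[Si](C)(C)C(C)(C)C)cc2)[C@@H]2[C@]1(C)CC[C@]2(O)C(C)C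
F2 | step 7 | (1S,2R,5S)-2-methyl-2-(2-methylprop-1-en-1-yl)-5-(propan-2-yl)-6-oxabicyclo[3.1.0]hexane-1-carbaldehyde | O=C[C@@]12O[C@]1(C(C)C)CC[C@]2(C)C=C(C)C
F0 | step 9 | none | none
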